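A small charge of catalyst, 31 µM to 120 µM, had worked on a racemic substrate and a solid reagent in three earlier runs. I had to say whether eta or alpha, one charge read at 12 h and at 20 h, held the larger excess of left-handed over right-handed product.

in all of them: solid reagent 77.5 mM
- larch: left-handed substrate 31 mM; right-handed substrate 31 mM; catalyst 31 µM; run made earlier
- oak: left-handed substrate 31 mM; right-handed substrate 31 mM; catalyst 120 µM; run made earlier
- birch: left-handed substrate 62 mM; right-handed substrate 62 mM; catalyst 62 µM; run made earlier
- eta: left-handed substrate 31 mM; right-handed substrate 31 mM; catalyst 62 µM; time 12 h
- alpha: left-handed substrate 31 mM; right-handed substrate 31 mM; catalyst 62 µM; time 20 h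

| run | time / h | left-handed product / % | right-handed product / % |
|---|---|---|---|
| larch | 1.50 | 1.0 | 0.8 |
| larch | 4.00 | 3.6 | 2.1 |
| larch | 8.00 | 7.1 | 7.2 |
| larch | 12.0 | 11.7 | 11.0 |
| oak | 3.00 | 3.7 | 3.5 |
| oak | 6.00 | 8.0 | 7.6 |
| oak | 10.0 | 13.3 | 12.8 |
| oak | 12.0 | 16.2 | 14.8 |
| birch | 1.00 | 0.3 | 0.4 |
| birch | 2.00 | 1.4 | 0.7 |
| birch | 5.00 | 3.2 | 3.6 |
| birch | 12.0 | 8.2 | 8.1 |

(readings scatter by 0.3 percentage points)

1. the winner by excess of left-handed product over right-handed product in the product; "neither" if no more than 2 percentage points parts them (eta / alpha / neither)
2. excess of left-handed product over right-handed product in the product at the end, eta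
3. excess of left-handed product over right-handed product in the product at the end, alpha

- catalyst is single-handed; left-handed substrate and right-handed substrate are mirror images of each other, charged as a racemate, each of them at the stated concentration
- solid, in amounts per volume of the solution: solid reagent
- the analysis behind the earlier runs scatters by 0.3 percentage points, standard deviation
- at the start none of the solid reagent is in solution
- an excess is below zero if the other one leads

I split the readings of all three runs into the first two and the last two of each. On average the readings put the left-handed product ahead of the right-handed by 0.48 percentage points early and 0.37 points late, while the mean sum of the two products rose from 5.52% to 19.5%. A fixed product ratio asks for 1.7 points late. Their mean, 0.42 points, is what I carried: the gap G, the left-handed product minus the right-handed product, taken as level while the products grow. The excess E is then G divided by the product sum S.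

Larch and oak bracket the catalyst of eta and alpha, and their mean S at 12 h was 26.9%. I drew S as a straight line from zero, at 1.39 mM/h. So on this drawing E falls along a hyperbola. It crosses a value equal to the margin where S is 21.2%, at 9.50 h. I reckoned 1.58% for eta and 0.950% for alpha, which differ by 0.63 points, less than the margin, so I said neither.

The forecast also said neither, but with 2.8% for eta and 2.6% for alpha, nearly flat where mine fell, holding that “the excess drops only slightly with conversion”.

The flasks gave neither: 1.79% for eta and 0.962% for alpha, 0.83 points apart.

    partner + catalyst + left-handed substrate → catalyst + left-handed product (k = 4.90 × 10⁵ /M²/h)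
    partner + catalyst + right-handed substrate → catalyst + right-handed product (k = 16000 /M²/h)
    left-handed substrate ⇌ right-handed substrate (k = 0.0700 /h)
    solid reagent ⇌ partner, rate k4*(cs4 - [partner]) while solid is left; crystals form when [partner] > cs4 (solubility = 17.0 mM, k = 0.110 /h)
    left-handed product ⇌ right-handed product (k = 2.20 /h)

The neighbouring flask is eta stopped at 3.0 h, earlier than the crossing. My line gives S of 6.73% there, and G over S gives an excess of 6.33%, larger than the value of the margin. That flask held an S of 5.56% and an excess of 9.36%.

The data are calculated for an exercise, noise included.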